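## Structural features

The target is a dihydrochalcone: two benzene rings joined by a three-carbon chain whose carbonyl carbon sits on ring A and whose two methylenes lead to ring B. Ring A is an acylphloroglucinol in which one oxygen is part of a fused 2,2-dimethyldihydropyran, that is a chroman (O1, C2 with two methyls, C3, C4, C4a, C8a). The ketone is on C6, hydroxyls are on C5 and C7, and C8 is the only ring-A carbon that bears hydrogen. Ring B is a para-hydroxyphenyl group with a 3-methylbut-2-enyl (prenyl) group ortho to its hydroxyl. There is no stereocentre, so the problem is one of regiochemistry and chemoselectivity. The fragile parts are the prenyl alkene, which is attacked by electrophilic oxidants and under acid closes onto the ring-B phenol, and the electron-rich acylphloroglucinol, which is easily oxidised and nucleophilic at C8. The real difficulty is to place the acyl group at C6 and not at C8 of a 5,7-dioxygenated chroman, and to prenylate ring B once while the far more nucleophilic ring A is left alone. The feature used here is that the C6 carbonyl has exactly two ortho carbons, C5 and C7, both oxygenated in the target, while a plain chroman is acylated at C6 (para to O1); the ketone oxygen can therefore direct both phenols into a finished carbon skeleton.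

## Logic of the disconnections

15 ⇒ 14. The first bond cut is the O–C(acyl) bond of an aryl ester on the ring-B oxygen. That phenol must be masked through the Lewis-acid, oxidative and palladium steps, and the mask must come off without acid, because acid would close the prenyl group onto that oxygen. An acyl group that is removed by methanolysis meets both needs and also deactivates ring B. The gain is protective only. The forward step must be a base-mediated cleavage mild enough for an acylphloroglucinol.

14 ⇒ 12 + 13. Next the bond between C3 of ring B and the prenyl CH2 is cut. The trisubstituted alkene cannot coexist with an electrophilic oxidant, so it has to enter after the oxidation. The cut leaves an aryl bromide, which is cheap to install and inert to the oxidation. The gain is that ring B carries only a halogen and an ester up to that point. The forward step must deliver the allyl unit through its CH2 terminus and tolerate two free phenols.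

12 ⇒ 9 (through 10 and 11). The two C–O bonds at C5 and C7 are cut. Both oxygens are ortho to the C6 ketone, so the ketone can direct their introduction. Removing them turns ring A into a plain chroman whose acylation has one sensible outcome, so the C6-versus-C8 ambiguity of phloroglucinol acylation or annulation disappears. The gain is large: a hexasubstituted benzene becomes a trisubstituted one. The demand is equally large: two successive directed oxidations, the second at crowded C5, beside an aryl ether, an α-methylene and ring B. The spectator groups of 9 were weighed against this demand and are kept:
- bromide and not iodide, because an aryl iodide would itself be oxidised to a hypervalent species;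
- an acid-stable, electron-withdrawing ester on the ring-B oxygen, because a free or alkylated phenol there would be oxidised;
- no alkene.

What is strengthened is the medium: an anhydride co-solvent keeps each new oxygen acylated (as in 10 and 11) until work-up.

9 ⇒ 4 + 7 (through 8). The C6–C(=O) bond is cut. This is the natural polarity for electrophilic acylation para to O1, and it divides the molecule into two halves of similar size. The gain is convergence. The demand is that the acyl donor neither cyclises onto its own ring nor loses its ester under a strong Lewis acid, which is why ring B is brominated and acylated on oxygen before this step.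

7 ⇒ 6 ⇒ 5. The ester O–acyl bond and the C–Br bond of ring B are removed in turn. Bromination comes first, while the free phenol activates and directs ortho and the para position is occupied by the side chain. The gain is a commercial hydroxy acid. The demand is mono-bromination, and then O-acylation in the presence of the carboxylic acid.

4 ⇒ 1 + 2 (through 3). The pyran ring is cut at C4–C4a and O1–C2, a formal [3+3] union of a phenol with a diene. The gain is two bulk chemicals. The demand is ortho and not para C-alkylation, followed by Markovnikov ring closure.

## Other disconnections considered

Alternative 1: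
- Cut: ring A at three bonds, C5–C6, C7–C8 and C4a–C5. It is then assembled from a dihydropyran carrying a diazoketone, A2, and a siloxyalkyne, A3, that already holds the ring-B chain with its ketone masked as a dioxolane.
- Forward key step: irradiation of A2 triggers a Wolff rearrangement to a vinylketene. [2+2] cycloaddition with the electron-rich alkyne A3 gives a 4-vinylcyclobutenone, four-electron ring opening gives a dienylketene, and six-electron electrocyclisation with tautomerisation closes ring A as the phenol A1 (free 5-OH, silylated 7-O, ketal at the carbonyl carbon on C6).
- In its favour: every ring-A substituent is placed by the connectivity of the two partners, so neither the C6/C8 question nor the hindered C5 position arises. The two ring-A oxygens emerge differentiated, the reaction belongs to a known class of aromatic annulation, and the plan is convergent.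
- Against it here: A2 and A3 each need several steps. A3 requires an alkynyl silyl ether next to a fully substituted ketal carbon, which is laborious to make and sterically demanding in the cycloaddition. The prenyl alkene of ring B has to pass through ketene chemistry and ultraviolet light. A1 still needs three unmasking operations, two of them acidic, at a stage when the prenyl group sits next to the ring-B oxygen and can cyclise onto it once the acetal is gone.
- Comparison: on structure this alternative is the better plan, because it fixes the ring-A pattern by construction, where the chosen plan relies on two successive directed C–H oxidations, the second at a crowded site. On mechanism it is also the safer one, since its key step has close precedent and the chosen key step stretches a mono-oxidation to a double one. On step economy it is clearly worse, a dozen or more operations against seven, and its end game is more exposed to acid than the single basic deprotection of the chosen route.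

Alternative 2:
- Cut: the pyran ring at C4–C4a, leading back to A5, the 1,1-dimethylpropargyl ether of the ring-A hydroxyl para to the ketone. A5 would come from the natural trihydroxy dihydrochalcone A6 by alkylation of its most acidic hydroxyl.
- Forward key step: the cationic gold species from AuCl(PPh3) and AgSbF6 coordinates the alkyne, the ortho carbon of ring A attacks it in a 6-endo fashion, and protodeauration gives the 2H-chromene A4.
- In its favour: the reaction type is well known for aryl propargyl ethers and has a purely thermal counterpart. The two ortho carbons of A5 are equivalent, so only one chromene can form, with O1 para to the acyl group by design. A4 would be reached in about two steps from an inexpensive material.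
- Against it here: A4 lacks the ring-B prenyl group and offers no handle for it. The C3–C4 double bond must still be hydrogenated. A late electrophilic prenylation would go to C8 or to oxygen of the much more nucleophilic ring A and not to ring B. Carrying a ring-B halide through would need a bromination that is selective in the presence of ring A, or a non-natural dihydrochalcone, and a hydrogenation that spares the C–Br bond.
- Comparison: in the regiochemistry of the chroman and in precedent for the key step this alternative is the equal or the better of the chosen plan, and it is shorter up to the bicyclic core. On the overall structure it is weaker, because it leaves the differentiation of ring B from ring A unsolved; the chosen plan settles that by building ring B with its bromide before the rings are joined. The step counts would be similar only if the ring-B problem could be solved in one or two steps, which is unlikely.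

Alternative 3:
- Cut: ring A between the acyl-bearing carbon and a neighbouring oxygen-bearing carbon, which unfolds it into the open-chain triketo ester A8.
- Forward key step: NaOMe in MeOH forms the carbanion at C6 of the chain, which attacks the C1 ester in a six-membered Claisen (Dieckmann-type) condensation. Loss of methanol and enolisation give the acylphloroglucinol A7.
- In its favour: it mirrors the biosynthetic folding, needs no aromatic starting material for ring A, attaches the acyl group to the ring without ambiguity, and belongs to a known family of polyketo ester cyclisations.
- Against it here: the same chain can fold by aldol condensation (C2 onto the C7 ketone) to a resorcylate, or lactonise to a pyranone, so the mode of closure depends delicately on conditions. A8 is a sensitive polycarbonyl compound that must be made by polyanion acylation. An acylphloroglucinol of the type of A7 is also reachable by a single ring acylation, so the key step buys little. The chroman ring (with its choice between closure para or ortho to the ketone), the allyl-to-prenyl exchange and the removal of the acetal all remain.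
- Comparison: on mechanism the alternative rests on known reactivity and is in that respect the better founded. On the oxygenation pattern of ring A it is the equal of the chosen plan. On structure it is weaker, because the chroman regiochemistry, which the chosen plan fixes in its first step, is left to a late and ambiguous cyclisation. On step economy it is longer, roughly ten to twelve steps.

Key step: step 5

Remark on the chemistry: ring A is numbered as a chroman throughout (O1, C2, C3, C4, C4a, C5 to C8, C8a), and it is assumed that the aryl trifluoroacetates formed in step 5 are cleaved by water on work-up, so that 12 is isolated as the free bisphenol.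

## Route

Step 1
Reactants: 1 phenol; 2 isoprene (2-methylbuta-1,3-diene)
Product: 4 2,2-dimethylchroman, via 2-(3-methylbut-2-enyl)phenol 3 (not isolated)
Conditions: 1 (3 equiv), 2 (1 equiv), AgOTf (5 mol %), ClCH2CH2Cl, rt; aq NaOH wash, distillation
Reagents that add atoms: none
Why: Acid-type activation of the diene leads to ortho Friedel–Crafts prenylation of the phenol (3), and Markovnikov hydroalkoxylation of the trisubstituted alkene then closes the six-membered ether; this phenol–diene annulation is an established chroman synthesis. Excess phenol limits double alkylation, and phenol and any para-alkylated phenol are removed by the base wash because 4 is the only non-acidic aromatic product.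

Step 2
Reactants: 5 3-(4-hydroxyphenyl)propanoic acid
Product: 6 3-(3-bromo-4-hydroxyphenyl)propanoic acid
Conditions: Br2 (1.0 equiv), AcOH, 15 °C to rt
Reagents that add atoms: bromine, BrBr
Why: Electrophilic aromatic bromination; the hydroxyl directs ortho and the para position is blocked by the side chain, and one equivalent at low temperature limits dibromination.

Step 3
Reactants: 6 3-(3-bromo-4-hydroxyphenyl)propanoic acid
Product: 7 3-[3-bromo-4-(pivaloyloxy)phenyl]propanoic acid
Conditions: PivCl (1.2 equiv), aq NaOH (2.5 equiv), THF, 0 °C; then HCl to pH 2
Reagents that add atoms: pivaloyl chloride, CC(C)(C)C(=O)Cl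
Why: Schotten–Baumann O-acylation; the phenoxide is far more nucleophilic than the carboxylate, any mixed anhydride is hydrolysed in the aqueous base, and the hindered aryl pivalate survives at 0 °C, so acidification returns the free acid.

Step 4
Reactants: 7 3-[3-bromo-4-(pivaloyloxy)phenyl]propanoic acid; 4 2,2-dimethylchroman
Product: 9 1-(2,2-dimethylchroman-6-yl)-3-[3-bromo-4-(pivaloyloxy)phenyl]propan-1-one, via acid chloride 8 (not isolated)
Conditions: (COCl)2, DMF (cat.), CH2Cl2, 0 °C to rt, evaporate; then 4 (1.1 equiv), AlCl3 (2.2 equiv), CH2Cl2, −10 to 0 °C; ice/HCl
Reagents that add atoms: none
Why: Friedel–Crafts acylation; the acylium ion from 8 attacks the chroman at C6, para to O1, the most activated and least hindered position. Ring B is deactivated by bromine and the acyloxy group, so cyclisation of 8 to an indanone does not compete, and the low temperature guards against Fries migration of the pivaloyl group and opening of the tertiary ether.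

Step 5
Reactants: 9 1-(2,2-dimethylchroman-6-yl)-3-[3-bromo-4-(pivaloyloxy)phenyl]propan-1-one
Product: 12 1-(5,7-dihydroxy-2,2-dimethylchroman-6-yl)-3-[3-bromo-4-(pivaloyloxy)phenyl]propan-1-one, via 7-trifluoroacetoxy ketone 10 (not isolated), via 5,7-bis(trifluoroacetoxy) ketone 11 (not isolated)
Conditions: Pd(OAc)2 (10 mol %, second charge later), PhI(O2CCF3)2 (3 equiv, in portions), CF3CO2H/(CF3CO)2O 9:1, 50 °C; then evaporate, THF/H2O, rt
Reagents that add atoms: [bis(trifluoroacetoxy)iodo]benzene, O=C(O[I](OC(=O)C(F)(F)F)c1ccccc1)C(F)(F)F; trifluoroacetic acid, OC(=O)C(F)(F)F (the two phenolic oxygens come from trifluoroacetate)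
Why: Proposed new method: the closest known reaction type is the Pd(OAc)2-catalysed, ketone-directed ortho C–H hydroxylation of aryl ketones with hypervalent iodine or persulfate oxidants in CF3CO2H, which is established for one ortho position; carrying it through twice on the same ketone is the untested part. The carbonyl oxygen binds electrophilic divalent palladium, concerted metalation–deprotonation at the less hindered C7 gives a five-membered palladacycle, PhI(O2CCF3)2 oxidises it to tetravalent palladium, and C–O reductive elimination releases the aryl trifluoroacetate 10 and divalent palladium. With (CF3CO)2O present the new oxygen stays acylated, so it neither forms the hydrogen bond that would tie up the carbonyl lone pair nor exposes a free phenol to the iodane; the ketone can then turn and direct a second cycle at C5 to give 11, and water cleaves both trifluoroacetates to 12. No ring is closed and no stereocentre is formed. The selectivity needed is C5 and C7 over C8, C4 and ring B: C8 is out of reach of a five-membered chelate, palladation of ring B through the ketone would need a seven-membered chelate, and ring B carries bromine and an acyloxy group that make it inert to the electrophilic metal and to the oxidant. The aryl bromide is untouched because no zerovalent palladium arises in this cycle, and the prenyl group is absent at this stage because an electron-rich alkene would be consumed by the iodane. The second oxygenation at C5, next to the C4 methylene, is expected to be the slow event, which is why catalyst and oxidant are added in portions.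

Step 6
Reactants: 12 1-(5,7-dihydroxy-2,2-dimethylchroman-6-yl)-3-[3-bromo-4-(pivaloyloxy)phenyl]propan-1-one; 13 tributyl(3-methylbut-2-enyl)stannane
Product: 14 1-(5,7-dihydroxy-2,2-dimethylchroman-6-yl)-3-[3-(3-methylbut-2-enyl)-4-(pivaloyloxy)phenyl]propan-1-one
Conditions: 13 (1.3 equiv), Pd(PPh3)4 (5 mol %), DMF (degassed), 100 °C
Reagents that add atoms: none
Why: Stille coupling; zerovalent palladium inserts into the C–Br bond (the ortho acyloxy group keeps ring B electron-poor enough), the allyl unit is transferred from tin, and reductive elimination from the less hindered CH2 terminus of the allyl ligand should give the linear prenyl arene. Ketone, pivalate and the two chelated phenols are inert under these neutral conditions.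

Step 7
Reactants: 14 1-(5,7-dihydroxy-2,2-dimethylchroman-6-yl)-3-[3-(3-methylbut-2-enyl)-4-(pivaloyloxy)phenyl]propan-1-one
Product: 15 1-(5,7-dihydroxy-2,2-dimethylchroman-6-yl)-3-[4-hydroxy-3-(3-methylbut-2-enyl)phenyl]propan-1-one (CNP0080516.0)
Conditions: K2CO3 (3 equiv), MeOH, rt; then dilute HCl to pH 5, 0 °C
Reagents that add atoms: none
Why: Base-mediated transesterification (methanolysis) of the aryl ester; a phenoxide is a good leaving group, so the pivalate is cleaved at room temperature, and nothing else in 14 is base-labile. No strong acid or heat is applied, so the o-prenylphenol does not cyclise.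

## Compound list

1 | phenol | Oc1ccccc1 | starting material
2 | isoprene | C=CC(C)=C | starting material
3 | 2-(3-methylbut-2-enyl)phenol | CC(C)=CCc1ccccc1O | intermediate
4 | 2,2-dimethylchroman (2,2-dimethyl-3,4-dihydro-2H-chromene) | CC1(C)CCc2ccccc2O1 | intermediate
5 | 3-(4-hydroxyphenyl)propanoic acid | OC(=O)CCc1ccc(O)cc1 | starting material
6 | 3-(3-bromo-4-hydroxyphenyl)propanoic acid | OC(=O)CCc1ccc(O)c(Br)c1 | intermediate
7 | 3-[3-bromo-4-(pivaloyloxy)phenyl]propanoic acid | CC(C)(C)C(=O)Oc1ccc(CCC(=O)O)cc1Br | intermediate
8 | 3-[3-bromo-4-(pivaloyloxy)phenyl]propanoyl chloride | CC(C)(C)C(=O)Oc1ccc(CCC(=O)Cl)cc1Br | intermediate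
9 | 1-(2,2-dimethylchroman-6-yl)-3-[3-bromo-4-(pivaloyloxy)phenyl]propan-1-one | CC(C)(C)C(=O)Oc1ccc(CCC(=O)c2ccc3OC(C)(C)CCc3c2)cc1Br | intermediate
10 | 1-[2,2-dimethyl-7-(trifluoroacetoxy)chroman-6-yl]-3-[3-bromo-4-(pivaloyloxy)phenyl]propan-1-one | CC(C)(C)C(=O)Oc1ccc(CCC(=O)c2cc3CCC(C)(C)Oc3cc2OC(=O)C(F)(F)F)cc1Br | intermediate
11 | 1-[2,2-dimethyl-5,7-bis(trifluoroacetoxy)chroman-6-yl]-3-[3-bromo-4-(pivaloyloxy)phenyl]propan-1-one | CC(C)(C)C(=O)Oc1ccc(CCC(=O)c2c(OC(=O)C(F)(F)F)cc3OC(C)(C)CCc3c2OC(=O)C(F)(F)F)cc1Br | intermediate
12 | 1-(5,7-dihydroxy-2,2-dimethylchroman-6-yl)-3-[3-bromo-4-(pivaloyloxy)phenyl]propan-1-one | CC(C)(C)C(=O)Oc1ccc(CCC(=O)c2c(O)cc3OC(C)(C)CCc3c2O)cc1Br | intermediate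
13 | tributyl(3-methylbut-2-enyl)stannane | CCCC[Sn](CCCC)(CCCC)CC=C(C)C | starting material
14 | 1-(5,7-dihydroxy-2,2-dimethylchroman-6-yl)-3-[3-(3-methylbut-2-enyl)-4-(pivaloyloxy)phenyl]propan-1-one | CC(C)(C)C(=O)Oc1ccc(CCC(=O)c2c(O)cc3OC(C)(C)CCc3c2O)cc1CC=C(C)C | intermediate
15 | 1-(5,7-dihydroxy-2,2-dimethylchroman-6-yl)-3-[4-hydroxy-3-(3-methylbut-2-enyl)phenyl]propan-1-one (CNP0080516.0) | CC(C)=CCc1cc(CCC(=O)c2c(O)cc3c(c2O)CCC(C)(C)O3)ccc1O | target

## Step count and least certain steps

Total: 7 steps. Longest linear sequence: 6 steps (steps 2 to 7, from 5 to 15). The chroman branch (step 1) joins at step 4.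

Step 5 (key step).
- What may go wrong: the reaction may stall after the first oxygenation, because palladation at C5 is hindered by the C4 methylene and the ring by then carries one electron-withdrawing trifluoroacetoxy group. Competing paths are oxidation of the α-methylene of the ketone by the iodane, dehydrogenation of the ketone to the enone by divalent palladium, and premature loss of a trifluoroacetyl group followed by oxidation of the exposed phenol.
- Fallback (known chemistry, the oxygens are brought in with the ring): it sets out from 7. Friedel–Crafts C-acylation of commercial benzene-1,3,5-triol with 7 in BF3·OEt2 at 70 °C should give 3-[3-bromo-4-(pivaloyloxy)phenyl]-1-(2,4,6-trihydroxyphenyl)propan-1-one F1. C-prenylation of F1 with 2-methylbut-3-en-2-ol and BF3·OEt2 in dioxane at room temperature should give 3-[3-bromo-4-(pivaloyloxy)phenyl]-1-[2,4,6-trihydroxy-3-(3-methylbut-2-enyl)phenyl]propan-1-one F2. Acid-catalysed hydroalkoxylation (TsOH, toluene, 80 °C) should then close the pyran ring onto the hydroxyl para to the ketone, the one not engaged in the hydrogen bond to the carbonyl, and the route is rejoined at 12. The weak point of this fallback is closure onto an ortho hydroxyl to the 8-acyl isomer, which would have to be separated.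

Step 6.
- What may go wrong: transfer of the allyl unit through its substituted terminus (branched 1,1-dimethylallyl product), protodestannylation of 13 by the acidic ring-A phenols, or sluggish oxidative addition.
- Fallback: it sets out from 12. Stille coupling with allyltributylstannane (Pd(PPh3)4, DMF, 90 °C), where the two allyl termini are equivalent, should give 1-(5,7-dihydroxy-2,2-dimethylchroman-6-yl)-3-[3-allyl-4-(pivaloyloxy)phenyl]propan-1-one F3. Cross-metathesis of F3 with excess 2-methylbut-2-ene and second-generation Grubbs catalyst in CH2Cl2 at 40 °C converts allyl into prenyl and rejoins the route at 14.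

Step 4.
- What may go wrong: Lewis-acid opening of the tertiary aryl ether of 4, Fries migration of the pivaloyl group, or tight complexation of AlCl3 by the ester and ether oxygens that stops the acylation.
- Fallback (cross-coupling in place of electrophilic substitution): it sets out from 4. Bromination with N-bromosuccinimide in MeCN at 0 °C should give 6-bromo-2,2-dimethylchroman F4. Mg in THF gives bromo(2,2-dimethylchroman-6-yl)magnesium F5, and ZnCl2 converts it into (2,2-dimethylchroman-6-yl)zinc chloride F6. Negishi acylation of F6 with acid chloride 8 (made from 7 as in step 4) and Pd(PPh3)4 (cat.) in THF at 0 °C to rt rejoins the route at 9. The arylzinc tolerates the pivalate, and the acyl chloride reacts with zerovalent palladium far faster than the aryl bromide.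

Step 1.
- What may go wrong: para-alkylation or double alkylation of phenol and oligomerisation of the diene, which would leave little ortho product to cyclise.
- Fallback (ortho attachment enforced by a sigmatropic shift): it sets out from 1. O-Alkylation with 3-chloro-3-methylbut-1-yne (K2CO3, KI, CuI cat., acetone, reflux) should give (2-methylbut-3-yn-2-yl)oxybenzene F7. Heating F7 in N,N-diethylaniline at 190 °C (propargyl Claisen rearrangement, hydrogen shift and six-electron ring closure) should give 2,2-dimethyl-2H-chromene F8. Hydrogenation of F8 (H2, Pd/C, EtOAc) rejoins the route at 4.

## Further compounds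

F1 | step 5 | 3-[3-bromo-4-(pivaloyloxy)phenyl]-1-(2,4,6-trihydroxyphenyl)propan-1-one | CC(C)(C)C(=O)Oc1ccc(CCC(=O)c2c(O)cc(O)cc2O)cc1Br
F2 | step 5 | 3-[3-bromo-4-(pivaloyloxy)phenyl]-1-[2,4,6-trihydroxy-3-(3-methylbut-2-enyl)phenyl]propan-1-one | CC(C)(C)C(=O)Oc1ccc(CCC(=O)c2c(O)cc(O)c(CC=C(C)C)c2O)cc1Br
F3 | step 6 | 1-(5,7-dihydroxy-2,2-dimethylchroman-6-yl)-3-[3-allyl-4-(pivaloyloxy)phenyl]propan-1-one | CC(C)(C)C(=O)Oc1ccc(CCC(=O)c2c(O)cc3OC(C)(C)CCc3c2O)cc1CC=C
F4 | step 4 | 6-bromo-2,2-dimethylchroman | CC1(C)CCc2cc(Br)ccc2O1
F5 | step 4 | bromo(2,2-dimethylchroman-6-yl)magnesium | CC1(C)CCc2cc([Mg]Br)ccc2O1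
F6 | step 4 | (2,2-dimethylchroman-6-yl)zinc chloride | CC1(C)CCc2cc([Zn]Cl)ccc2O1
F7 | step 1 | (2-methylbut-3-yn-2-yl)oxybenzene | CC(C)(C#C)Oc1ccccc1
F8 | step 1 | 2,2-dimethyl-2H-chromene | CC1(C)C=Cc2ccccc2O1
A1 | alternative 1 | 2-{2-[4-(methoxymethoxy)-3-(3-methylbut-2-enyl)phenyl]ethyl}-2-[5-hydroxy-2,2-dimethyl-7-(triisopropylsilyloxy)chroman-6-yl]-1,3-dioxolane | CC(C)=CCc1cc(CCC4(OCCO4)c2c(O)c3CCC(C)(C)Oc3cc2O[Si](C(C)C)(C(C)C)C(C)C)ccc1OCOC
A2 | alternative 1 | 2-diazo-1-(6,6-dimethyl-5,6-dihydro-4H-pyran-2-yl)ethan-1-one | CC1(C)CCC=C(O1)C(=O)C=[N+]=[N-]
A3 | alternative 1 | triisopropyl[(2-{2-[4-(methoxymethoxy)-3-(3-methylbut-2-enyl)phenyl]ethyl}-1,3-dioxolan-2-yl)ethynyloxy]silane | CC(C)=CCc1cc(CCC2(OCCO2)C#CO[Si](C(C)C)(C(C)C)C(C)C)ccc1OCOC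
A4 | alternative 2 | 1-(5,7-dihydroxy-2,2-dimethyl-2H-chromen-6-yl)-3-(4-hydroxyphenyl)propan-1-one | CC1(C)C=Cc2c(O1)cc(O)c(C(=O)CCc3ccc(O)cc3)c2O
A5 | alternative 2 | 1-[2,6-dihydroxy-4-(2-methylbut-3-yn-2-yloxy)phenyl]-3-(4-hydroxyphenyl)propan-1-one | C#CC(C)(C)Oc1cc(O)c(C(=O)CCc2ccc(O)cc2)c(O)c1
A6 | alternative 2 | 3-(4-hydroxyphenyl)-1-(2,4,6-trihydroxyphenyl)propan-1-one | O=C(CCc1ccc(O)cc1)c1c(O)cc(O)cc1O
A7 | alternative 3 | 3-[3-allyl-4-(methoxymethoxy)phenyl]-1-(2,4,6-trihydroxyphenyl)propan-1-one | C=CCc1cc(CCC(=O)c2c(O)cc(O)cc2O)ccc1OCOC
A8 | alternative 3 | methyl 9-[3-allyl-4-(methoxymethoxy)phenyl]-3,5,7-trioxononanoate | COC(=O)CC(=O)CC(=O)CC(=O)CCc1ccc(OCOC)c(CC=C)c1
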